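Retrosynthesis: the O1 isovalerate and O7 coumarate come off first, then the pyran is cut at O2 (lactol) and at C3–C4 (formyl carbon on the C11 ester); the 7β,8α-diol that remains is traced through an 11,8-lactone to a 7β,8β-epoxide.
The cyclopentene is cut at C7=C8 (ring-closing metathesis) and at C5–C9 (Ireland–Claisen rearrangement), which gives dienol 4 and butenoic acid 8.
Forward: ester 9, C5–C9 by the Claisen, the carbocycle by metathesis, the bridging lactone (C8–O) in the key step, the pyran last (C3–C4, then the O2 bridge), finally the C1 and C7 esters.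
Stereochemistry: C5 and C9 come from the chiral boron controller and the chair transition state of the Claisen; the epoxide forms anti to both α branches; C8 is inverted by the tethered carboxyl while C7 keeps the epoxide oxygen; C1 is set by acylation of the lactol on the convex β face.
Enabling feature: O8 on the tertiary ring carbon C8 stands on the α face of the cyclopentane, cis to the C4–C11 branch on C5 and trans to O7, so a C11 carboxyl reaches C8 from that face through a six-membered lactone ring (2-oxabicyclo[3.2.1]octan-3-one) and turns the readily made β-epoxide into the 7β,8α-diol.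
Key step: step 14

Convention: iridoid numbering is used (C1, O2, C3, C4, ring C5–C9, C10 on C8, C11 on C4); α/β refer to the usual drawing with H-5 and H-9 β, so the C1 and C4 branches on the cyclopentane are α. Lactols and silyl acetals 27–31 are drawn as 1β anomers; their anomeric composition is immaterial because C1 is fixed only in step 24.
Assumption: the (S,S)-controller is taken to deliver the (2S,3R)-acid 12; the sense of induction for this 3-substituted but-3-enoate has to be confirmed on the first run, and the (R,R)-controller is used in the same way should it prove opposite.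

Step 1
Reactants: 1 propargyl alcohol; 2 allyl bromide
Product: 3 hex-5-en-2-yn-1-ol
Conditions: CuI (10 mol%), K2CO3, n-Bu4NI (cat.), DMF, rt
Reagents that add atoms: none
Why: Copper-catalysed allylation of a terminal alkyne (the copper acetylide formed with K2CO3 displaces the allylic bromide) gives the skipped enyne with the free hydroxyl untouched, and no stereocentre is formed.

Step 2
Reactants: 3 hex-5-en-2-yn-1-ol
Product: 4 (2E)-hexa-2,5-dien-1-ol
Conditions: LiAlH4, THF, 0 °C → reflux; aq. NaOH work-up
Reagents that add atoms: none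
Why: Hydroxyl-directed trans-hydroalumination of the propargylic alcohol and protonolysis of the vinylalane give the E-allylic alcohol only, while the isolated terminal alkene does not react.

Step 3
Reactants: 5 monomethyl itaconate
Product: 6 methyl 3-(hydroxymethyl)but-3-enoate
Conditions: BH3·SMe2 (1.0 equiv), THF, −10 °C → rt; MeOH quench
Reagents that add atoms: none
Why: Chemoselective borane reduction, in which the free carboxyl is reduced through its acyloxyborane much faster than the methyl ester is attacked or the electron-poor 1,1-disubstituted alkene is hydroborated; the hydroxy ester is silylated at once so that it does not lactonise.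

Step 4
Reactants: 6 methyl 3-(hydroxymethyl)but-3-enoate
Product: 7 methyl 3-{[(tert-butyldiphenylsilyl)oxy]methyl}but-3-enoate
Conditions: t-BuPh2SiCl, imidazole, CH2Cl2, 0 °C → rt
Reagents that add atoms: tert-butyl(chloro)diphenylsilane, CC(C)(C)[Si](Cl)(c1ccccc1)c1ccccc1
Why: Imidazole-mediated silylation of the primary alcohol; the TBDPS ether withstands base, hydride, peracid and acid later and, being an ether, neither withdraws much electron density from C8 nor can take part in the epoxide opening.

Step 5
Reactants: 7 methyl 3-{[(tert-butyldiphenylsilyl)oxy]methyl}but-3-enoate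
Product: 8 3-{[(tert-butyldiphenylsilyl)oxy]methyl}but-3-enoic acid
Conditions: LiOH, THF/H2O, 0 °C; then aq. HCl to pH 3
Reagents that add atoms: lithium hydroxide, [Li+].[OH-]
Why: Saponification of the methyl ester at 0 °C, where the carboxylate once formed is no longer enolisable, so the β,γ-alkene does not move into conjugation.

Step 6
Reactants: 8 3-{[(tert-butyldiphenylsilyl)oxy]methyl}but-3-enoic acid; 4 (2E)-hexa-2,5-dien-1-ol
Product: 9 (2E)-hexa-2,5-dien-1-yl 3-{[(tert-butyldiphenylsilyl)oxy]methyl}but-3-enoate
Conditions: EDC·HCl, DMAP (cat.), CH2Cl2, 0 °C → rt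
Reagents that add atoms: none
Why: Steglich esterification joins the two fragments under near-neutral conditions that leave the β,γ-unsaturated acid and the skipped diene unchanged.

Step 7
Reactants: 9 (2E)-hexa-2,5-dien-1-yl 3-{[(tert-butyldiphenylsilyl)oxy]methyl}but-3-enoate
Product: 12 (2S,3R)-2-[3-{(tert-butyldiphenylsilyl)oxy}prop-1-en-2-yl]-3-ethenylhex-5-enoic acid, via boron enolate 10 (not isolated), via boron carboxylate 11 (not isolated)
Conditions: (4S,5S)-2-bromo-1,3-bis{[3,5-bis(trifluoromethyl)phenyl]sulfonyl}-4,5-diphenyl-1,3,2-diazaborolidine (1.2 equiv, made in the flask from the (S,S)-bis-sulfonamide and BBr3 in CH2Cl2), Et3N, toluene/hexane, −78 °C, then −20 → 4 °C; aq. work-up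
Reagents that add atoms: none
Why: Enantioselective Ireland–Claisen rearrangement of a chiral boron enolate, in which Et3N in toluene–hexane gives the E(O) enolate (C8 branch cis to the allyloxy oxygen) that rearranges with the E alkene through a chair transition state to the anti acid, the relative configuration that puts the C1 and C4 branches cis on the later ring, while the C2-symmetric sulfonamide ligand on boron shields one enolate face and so fixes C9 and C5 together.

Step 8
Reactants: 12 (2S,3R)-2-[3-{(tert-butyldiphenylsilyl)oxy}prop-1-en-2-yl]-3-ethenylhex-5-enoic acid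
Product: 13 (2S,3R)-2-[3-{(tert-butyldiphenylsilyl)oxy}prop-1-en-2-yl]-3-ethenylhex-5-en-1-ol
Conditions: LiAlH4, Et2O, 0 °C → rt
Reagents that add atoms: none
Why: Hydride reduction of the acid through its lithium carboxylate, whose α-hydrogen is not acidic, so C9 neither epimerises nor loses the β,γ position of its alkene, and the silyl ether survives at this temperature.

Step 9
Reactants: 13 (2S,3R)-2-[3-{(tert-butyldiphenylsilyl)oxy}prop-1-en-2-yl]-3-ethenylhex-5-en-1-ol
Product: 14 tert-butyldimethylsilyl ether of 13 (O1 TBS; O10 TBDPS)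
Conditions: t-BuMe2SiCl, imidazole, CH2Cl2, 0 °C → rt
Reagents that add atoms: tert-butyl(chloro)dimethylsilane, CC(C)(C)[Si](C)(C)Cl
Why: Standard silylation; a TBS ether on O1 is inert in the epoxide opening, keeps C9 free of electron-withdrawing carbonyl groups and can later be removed in the presence of the bulkier TBDPS group on O10.

Step 10
Reactants: 14 tert-butyldimethylsilyl ether of 13
Product: 15 (4R,5S)-cyclopentene (C7=C8 ring alkene; 5α-vinyl; 9α-CH2OTBS; C10 OTBDPS on C8)
Conditions: second-generation Grubbs catalyst (H2IMes)(PCy3)Cl2Ru=CHPh (5 mol%), CH2Cl2 (5 mM), 40 °C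
Reagents that add atoms: none
Why: Ring-closing metathesis between the allyl terminus and the 1,1-disubstituted alkene closes the five-membered ring with loss of ethene (the vinyl group on C5 could only close a cyclobutene and stays), and the two stereocentres are not involved.

Step 11
Reactants: 15 (4R,5S)-cyclopentene
Product: 16 7β,8β-epoxide of 15
Conditions: m-CPBA (1.05 equiv), CH2Cl2, −20 → 0 °C
Reagents that add atoms: 3-chloroperoxybenzoic acid, OOC(=O)c1cccc(Cl)c1
Why: Prilezhaev epoxidation, in which the trisubstituted ring alkene reacts far faster than the monosubstituted vinyl group and, with no hydrogen-bond donor in the substrate, the peracid comes from the β face, anti to the α branches on the allylic C9 and on C5, which sets C7 and C8 of the convex epoxide.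

Step 12
Reactants: 16 7β,8β-epoxide of 15
Product: 18 7β,8β-epoxy alcohol (C11 CH2OH on the C4 arm), via alkylborane 17 (not isolated)
Conditions: 9-BBN, THF, 0 °C → rt; then NaOH, H2O2, 0 °C
Reagents that add atoms: hydrogen peroxide, OO
Why: Anti-Markovnikov hydroboration of the terminal vinyl group by the bulky dialkylborane, which does not open epoxides at this temperature, followed by oxidation of the C–B bond, gives the C11 primary alcohol.

Step 13
Reactants: 18 7β,8β-epoxy alcohol
Product: 19 7β,8β-epoxy cyclopentaneacetic acid (C11 carboxyl; O1 TBS; O10 TBDPS)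
Conditions: TEMPO (cat.), PhI(OAc)2, MeCN/aq. phosphate buffer (pH 7), 0 °C → rt
Reagents that add atoms: water, O
Why: Oxoammonium (TEMPO) oxidation of the primary alcohol through the aldehyde hydrate to the carboxylic acid under buffered conditions that spare the epoxide and both silyl ethers; the epoxy acid is taken on without chromatography.

Step 14
Reactants: 19 7β,8β-epoxy cyclopentaneacetic acid
Product: 20 bridged 11,8-lactone with free 7β-hydroxyl (2-oxabicyclo[3.2.1]octan-3-one; 8β-CH2OTBDPS; 9α-CH2OTBS)
Conditions: camphorsulfonic acid (0.1 equiv), CH2Cl2, 0 °C → rt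
Reagents that add atoms: none
Why: Camphorsulfonic acid protonates the epoxide oxygen, the bond to the tertiary C8 lengthens, and the carbonyl oxygen of the C11 carboxyl, held on the α face by the C4 arm on C5, attacks C8 anti to the departing oxygen, after which loss of a proton gives the lactone and leaves the former epoxide oxygen as the 7β-hydroxyl. The closest known reaction type is the acid-catalysed lactonisation of epoxy acids at the more substituted epoxide carbon. The one new ring, the six-membered lactone of a 2-oxabicyclo[3.2.1]octan-3-one, closes 6-exo-tet, the breaking epoxide C–O bond lying outside it. The one new stereocentre, C8, is set by inversion because the tether can deliver the carboxyl only to the α face, so O8 ends α and C10 β, while C7 keeps the β oxygen placed in step 11. The step needs attack at C8 and not at C7, both of which would give bridged six-membered lactones; the cation-stabilising tertiary C8 is favoured under a Brønsted acid in a non-coordinating solvent, and the substrate carries only silyl ethers on O1 and O10 (no carbonyl on C9), which keeps C8 as electron-rich as possible. These ethers can neither act as neighbouring groups nor ionise under catalytic acid.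

Step 15
Reactants: 20 bridged 11,8-lactone
Product: 21 methyl ester with 7β,8α-diol (C11 CO2Me on the C4 arm; O1 TBS; O10 TBDPS)
Conditions: K2CO3 (cat.), MeOH, 0 °C
Reagents that add atoms: methanol, CO
Why: Base-catalysed transesterification opens the strained bridged lactone of the tertiary alcohol to the methyl ester and the free 8α-hydroxyl without touching a stereocentre or the silyl ethers.

Step 16
Reactants: 21 methyl ester with 7β,8α-diol; 22 methyl formate
Product: 24 β-methoxyacrylate (C3 methyl enol ether on C4; E isomer drawn), via hydroxymethylene ester 23 (not isolated)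
Conditions: LiN(i-Pr)2 (3.3 equiv), THF, −78 °C; HCO2Me, −78 → −20 °C; MeOH, then aq. NH4Cl; crude enol: Me3SiCHN2, MeOH/toluene, 0 °C
Reagents that add atoms: (trimethylsilyl)diazomethane, C[Si](C)(C)C=[N+]=[N-]
Why: Crossed Claisen formylation of the ester enolate (the substrate is deprotonated three times, so the C8 alkoxide never meets an electrophilic ester and cannot relactonise, and the methanol treatment cleaves any O-formate), followed by O-methylation of the acidic enol, which masks C3 as an inert enol ether of either geometry while C1 is oxidised.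

Step 17
Reactants: 24 β-methoxyacrylate
Product: 25 C1 primary alcohol (O10 TBDPS kept)
Conditions: HF·pyridine, pyridine, THF, 0 °C → rt
Reagents that add atoms: none
Why: Selective desilylation, since buffered HF cleaves the unhindered primary TBS ether on O1 much faster than the neopentyl-type TBDPS ether on O10.

Step 18
Reactants: 25 C1 primary alcohol
Product: 26 C1 aldehyde
Conditions: TEMPO (cat.), PhI(OAc)2, CH2Cl2, 0 °C → rt
Reagents that add atoms: none
Why: TEMPO/PhI(OAc)2 oxidises the primary alcohol selectively beside the secondary C7 and tertiary C8 hydroxyls and stops at the aldehyde without water, under non-basic conditions in which the β-hydroxy aldehyde neither epimerises at C9 nor undergoes retro-aldol cleavage.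

Step 19
Reactants: 26 C1 aldehyde
Product: 27 lactol (methyl 1β,7β,8α-trihydroxy-10-O-TBDPS-iridoid-3-en-11-oate)
Conditions: p-TsOH·H2O (0.2 equiv), THF/H2O, rt → 40 °C
Reagents that add atoms: water, O
Why: Acid-catalysed acetal exchange, in which the hydrated C1 aldehyde adds to C3 of the β-methoxyacrylate and methanol is lost to close the six-membered pyran (the ring–chain closure usual for iridoid aglycones), and under the equilibrating acid the C1 hydroxyl takes the anomerically favoured pseudo-axial β position on the convex face.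

Step 20
Reactants: 27 lactol
Product: 28 1,7-bis-O-triethylsilyl derivative of 27
Conditions: Et3SiCl, imidazole, DMAP (cat.), DMF, 0 °C → rt
Reagents that add atoms: chlorotriethylsilane, CC[Si](Cl)(CC)CC
Why: Silylation of the lactol and of the secondary C7 hydroxyl (the tertiary C8 hydroxyl does not react under these conditions); the lactol has to be capped as a silyl acetal because its aluminium alkoxide would ring-open to an aldehyde during the hydride reduction.

Step 21
Reactants: 28 1,7-bis-O-triethylsilyl derivative
Product: 29 C11 allylic alcohol (1,7-bis-O-TES; 10-O-TBDPS)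
Conditions: i-Bu2AlH (3.5 equiv), CH2Cl2, −78 °C; aq. KNaC4H4O6 work-up
Reagents that add atoms: none
Why: 1,2-Reduction of the vinylogous carbonate ester by i-Bu2AlH gives the C11 allylic alcohol, the silyl acetal and the silyl ethers being inert to the hydride.

Step 22
Reactants: 29 C11 allylic alcohol
Product: 30 11-O-TBDPS ether (1,7-bis-O-TES; 10,11-bis-O-TBDPS)
Conditions: t-BuPh2SiCl, imidazole, CH2Cl2, 0 °C
Reagents that add atoms: tert-butyl(chloro)diphenylsilane, CC(C)(C)[Si](Cl)(c1ccccc1)c1ccccc1
Why: Silylation of the only unhindered hydroxyl, the primary allylic one, with a group that outlasts both TES removals.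

Step 23
Reactants: 30 11-O-TBDPS ether
Product: 31 lactol with free 1β-hydroxyl (7-O-TES; 10,11-bis-O-TBDPS)
Conditions: Bu4NF/AcOH (1:1, 1.1 equiv), THF, −40 → −20 °C
Reagents that add atoms: none
Why: Selective desilylation, since the silyl acetal at C1 (a lactol is a far better leaving group than an alcohol) is cleaved by buffered fluoride well before the hindered secondary TES ether at C7, and the acetic acid keeps the liberated lactol from opening as its alkoxide; 31 is used without chromatography.

Step 24
Reactants: 31 lactol with free 1β-hydroxyl; 32 isovaleric anhydride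
Product: 33 1β-O-isovaleryl derivative (7-O-TES; 10,11-bis-O-TBDPS)
Conditions: Et3N, DMAP (cat.), CH2Cl2, −20 → 0 °C
Reagents that add atoms: none
Why: DMAP-catalysed acylation of the lactol hydroxyl, the only reactive hydroxyl left, in which the anomers equilibrate and the acyl group is taken up on the convex β face, trans to C8 and pseudo-axial (anomeric effect), to give the 1β ester.

Step 25
Reactants: 33 1β-O-isovaleryl derivative
Product: 34 7β-alcohol (1β-O-isovaleryl; 10,11-bis-O-TBDPS)
Conditions: HF·pyridine, pyridine, THF, 0 °C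
Reagents that add atoms: none
Why: Selective desilylation, buffered HF removing the secondary TES ether while the two primary TBDPS ethers and the acyl acetal stay.

Step 26
Reactants: 35 p-coumaric acid
Product: 37 (2E)-3-{4-[(tert-butyldimethylsilyl)oxy]phenyl}prop-2-enoic acid, via silyl ester 36 (not isolated)
Conditions: t-BuMe2SiCl (2.2 equiv), imidazole, DMF, rt; then AcOH/THF/H2O, rt
Reagents that add atoms: tert-butyl(chloro)dimethylsilane, CC(C)(C)[Si](C)(C)Cl
Why: Silylation of both the phenol and the carboxyl followed by hydrolysis of the much more labile silyl ester leaves the aryl silyl ether, which blocks the phenol during the esterification.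

Step 27
Reactants: 34 7β-alcohol; 37 (2E)-3-{4-[(tert-butyldimethylsilyl)oxy]phenyl}prop-2-enoic acid
Product: 38 silyl-protected luzonoid A (7-O-(4-O-TBS-coumaroyl); 10,11-bis-O-TBDPS)
Conditions: EDC·HCl, DMAP, CH2Cl2, 0 °C → rt
Reagents that add atoms: none
Why: Steglich esterification of the secondary 7β-hydroxyl with retention at C7; the tertiary C8 hydroxyl is not acylated and the acyl acetal tolerates these conditions.

Step 28
Reactants: 38 silyl-protected luzonoid A
Product: 39 luzonoid A
Conditions: Bu4NF/AcOH (1:1, excess), THF, 0 °C → rt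
Reagents that add atoms: none
Why: Fluoride cleavage of the aryl TBS ether and the two primary TBDPS ethers, with the acetic acid buffer suppressing acyl migration from O7 to O10 and loss of the C1 acyl acetal.

Compound list
1 | propargyl alcohol (prop-2-yn-1-ol) | C#CCO | starting material
2 | allyl bromide (3-bromoprop-1-ene) | C=CCBr | starting material
3 | hex-5-en-2-yn-1-ol | C=CCC#CCO | intermediate
4 | (2E)-hexa-2,5-dien-1-ol | C=CC/C=C/CO | intermediate
5 | monomethyl itaconate (4-methoxy-2-methylidene-4-oxobutanoic acid) | COC(=O)CC(=C)C(=O)O | starting material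
6 | methyl 3-(hydroxymethyl)but-3-enoate | COC(=O)CC(=C)CO | intermediate
7 | methyl 3-{[(tert-butyldiphenylsilyl)oxy]methyl}but-3-enoate | COC(=O)CC(=C)CO[Si](c1ccccc1)(c1ccccc1)C(C)(C)C | intermediate
8 | 3-{[(tert-butyldiphenylsilyl)oxy]methyl}but-3-enoic acid | OC(=O)CC(=C)CO[Si](c1ccccc1)(c1ccccc1)C(C)(C)C | intermediate
9 | (2E)-hexa-2,5-dien-1-yl 3-{[(tert-butyldiphenylsilyl)oxy]methyl}but-3-enoate | C=CC/C=C/COC(=O)CC(=C)CO[Si](c1ccccc1)(c1ccccc1)C(C)(C)C | intermediate
10 | E(O) boron enolate of 9 (O-bound (4S,5S)-diazaborolidine) | C=CC/C=C/CO/C(=C\C(=C)CO[Si](c1ccccc1)(c1ccccc1)C(C)(C)C)OB1N(S(=O)(=O)c2cc(C(F)(F)F)cc(C(F)(F)F)c2)[C@@H](c2ccccc2)[C@H](c2ccccc2)N1S(=O)(=O)c1cc(C(F)(F)F)cc(C(F)(F)F)c1 | intermediate (not isolated)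
11 | boron carboxylate of acid 12 | C=C[C@@H](CC=C)[C@@H](C(=C)CO[Si](c1ccccc1)(c1ccccc1)C(C)(C)C)C(=O)OB1N(S(=O)(=O)c2cc(C(F)(F)F)cc(C(F)(F)F)c2)[C@@H](c2ccccc2)[C@H](c2ccccc2)N1S(=O)(=O)c1cc(C(F)(F)F)cc(C(F)(F)F)c1 | intermediate (not isolated)
12 | (2S,3R)-2-[3-{(tert-butyldiphenylsilyl)oxy}prop-1-en-2-yl]-3-ethenylhex-5-enoic acid | C=C[C@@H](CC=C)[C@@H](C(=C)CO[Si](c1ccccc1)(c1ccccc1)C(C)(C)C)C(=O)O | intermediate
13 | (2S,3R)-2-[3-{(tert-butyldiphenylsilyl)oxy}prop-1-en-2-yl]-3-ethenylhex-5-en-1-ol | C=C[C@@H](CC=C)[C@@H](C(=C)CO[Si](c1ccccc1)(c1ccccc1)C(C)(C)C)CO | intermediate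
14 | tert-butyldimethylsilyl ether of 13 | C=C[C@@H](CC=C)[C@@H](C(=C)CO[Si](c1ccccc1)(c1ccccc1)C(C)(C)C)CO[Si](C)(C)C(C)(C)C | intermediate
15 | (4R,5S)-4-ethenyl-5-{[(tert-butyldimethylsilyl)oxy]methyl}-1-{[(tert-butyldiphenylsilyl)oxy]methyl}cyclopent-1-ene (C7=C8; 5α-vinyl; 9α-CH2OTBS) | C=C[C@H]1CC=C(CO[Si](c2ccccc2)(c2ccccc2)C(C)(C)C)[C@H]1CO[Si](C)(C)C(C)(C)C | intermediate
16 | 7β,8β-epoxide of 15 | C=C[C@H]1C[C@@H]2O[C@]2(CO[Si](c3ccccc3)(c3ccccc3)C(C)(C)C)[C@H]1CO[Si](C)(C)C(C)(C)C | intermediate
17 | B-alkyl-9-borabicyclo[3.3.1]nonane adduct of 16 (boron on C11) | C(CB1C2CCCC1CCC2)[C@H]1C[C@@H]2O[C@]2(CO[Si](c3ccccc3)(c3ccccc3)C(C)(C)C)[C@H]1CO[Si](C)(C)C(C)(C)C | intermediate (not isolated)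
18 | 7β,8β-epoxy alcohol (C11 CH2OH) | OCC[C@H]1C[C@@H]2O[C@]2(CO[Si](c3ccccc3)(c3ccccc3)C(C)(C)C)[C@H]1CO[Si](C)(C)C(C)(C)C | intermediate
19 | 7β,8β-epoxy cyclopentaneacetic acid (C11 carboxyl; O1 TBS; O10 TBDPS) | OC(=O)C[C@H]1C[C@@H]2O[C@]2(CO[Si](c3ccccc3)(c3ccccc3)C(C)(C)C)[C@H]1CO[Si](C)(C)C(C)(C)C | intermediate
20 | bridged 11,8-lactone with free 7β-hydroxyl (2-oxabicyclo[3.2.1]octan-3-one) | O=C1C[C@H]2C[C@H](O)[C@@](CO[Si](c3ccccc3)(c3ccccc3)C(C)(C)C)(O1)[C@H]2CO[Si](C)(C)C(C)(C)C | intermediate
21 | methyl ester with 7β,8α-diol | COC(=O)C[C@H]1C[C@H](O)[C@](O)(CO[Si](c2ccccc2)(c2ccccc2)C(C)(C)C)[C@H]1CO[Si](C)(C)C(C)(C)C | intermediate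
22 | methyl formate | COC=O | starting material
23 | (Z)-hydroxymethylene ester (C3 enol on C4) | COC(=O)/C(=C\O)[C@H]1C[C@H](O)[C@](O)(CO[Si](c2ccccc2)(c2ccccc2)C(C)(C)C)[C@H]1CO[Si](C)(C)C(C)(C)C | intermediate (not isolated)
24 | β-methoxyacrylate (C3 methyl enol ether; E drawn) | COC(=O)/C(=C/OC)[C@H]1C[C@H](O)[C@](O)(CO[Si](c2ccccc2)(c2ccccc2)C(C)(C)C)[C@H]1CO[Si](C)(C)C(C)(C)C | intermediate
25 | C1 primary alcohol of 24 | COC(=O)/C(=C/OC)[C@H]1C[C@H](O)[C@](O)(CO[Si](c2ccccc2)(c2ccccc2)C(C)(C)C)[C@H]1CO | intermediate
26 | C1 aldehyde | COC(=O)/C(=C/OC)[C@H]1C[C@H](O)[C@](O)(CO[Si](c2ccccc2)(c2ccccc2)C(C)(C)C)[C@H]1C=O | intermediate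
27 | lactol, methyl 1β,7β,8α-trihydroxy-10-O-TBDPS-iridoid-3-en-11-oate | O[C@@H]1OC=C(C(=O)OC)[C@H]2C[C@H](O)[C@](O)(CO[Si](c3ccccc3)(c3ccccc3)C(C)(C)C)[C@@H]12 | intermediate
28 | 1,7-bis-O-triethylsilyl derivative of 27 | CC[Si](CC)(CC)O[C@@H]1OC=C(C(=O)OC)[C@H]2C[C@H](O[Si](CC)(CC)CC)[C@](O)(CO[Si](c3ccccc3)(c3ccccc3)C(C)(C)C)[C@@H]12 | intermediate
29 | C11 allylic alcohol (1,7-bis-O-TES; 10-O-TBDPS) | CC[Si](CC)(CC)O[C@@H]1OC=C(CO)[C@H]2C[C@H](O[Si](CC)(CC)CC)[C@](O)(CO[Si](c3ccccc3)(c3ccccc3)C(C)(C)C)[C@@H]12 | intermediate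
30 | 11-O-TBDPS ether (1,7-bis-O-TES; 10,11-bis-O-TBDPS) | CC[Si](CC)(CC)O[C@@H]1OC=C(CO[Si](c3ccccc3)(c3ccccc3)C(C)(C)C)[C@H]2C[C@H](O[Si](CC)(CC)CC)[C@](O)(CO[Si](c3ccccc3)(c3ccccc3)C(C)(C)C)[C@@H]12 | intermediate
31 | lactol with free 1β-hydroxyl (7-O-TES; 10,11-bis-O-TBDPS) | O[C@@H]1OC=C(CO[Si](c3ccccc3)(c3ccccc3)C(C)(C)C)[C@H]2C[C@H](O[Si](CC)(CC)CC)[C@](O)(CO[Si](c3ccccc3)(c3ccccc3)C(C)(C)C)[C@@H]12 | intermediate
32 | isovaleric anhydride (3-methylbutanoic anhydride) | CC(C)CC(=O)OC(=O)CC(C)C | starting material
33 | 1β-O-isovaleryl derivative (7-O-TES; 10,11-bis-O-TBDPS) | CC(C)CC(=O)O[C@@H]1OC=C(CO[Si](c3ccccc3)(c3ccccc3)C(C)(C)C)[C@H]2C[C@H](O[Si](CC)(CC)CC)[C@](O)(CO[Si](c3ccccc3)(c3ccccc3)C(C)(C)C)[C@@H]12 | intermediate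
34 | 7β-alcohol (1β-O-isovaleryl; 10,11-bis-O-TBDPS) | CC(C)CC(=O)O[C@@H]1OC=C(CO[Si](c3ccccc3)(c3ccccc3)C(C)(C)C)[C@H]2C[C@H](O)[C@](O)(CO[Si](c3ccccc3)(c3ccccc3)C(C)(C)C)[C@@H]12 | intermediate
35 | p-coumaric acid ((2E)-3-(4-hydroxyphenyl)prop-2-enoic acid) | OC(=O)/C=C/c1ccc(O)cc1 | starting material
36 | tert-butyldimethylsilyl (2E)-3-{4-[(tert-butyldimethylsilyl)oxy]phenyl}prop-2-enoate | CC(C)(C)[Si](C)(C)OC(=O)/C=C/c1ccc(O[Si](C)(C)C(C)(C)C)cc1 | intermediate (not isolated)
37 | (2E)-3-{4-[(tert-butyldimethylsilyl)oxy]phenyl}prop-2-enoic acid | OC(=O)/C=C/c1ccc(O[Si](C)(C)C(C)(C)C)cc1 | intermediate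
38 | silyl-protected luzonoid A (7-O-(4-O-TBS-coumaroyl); 10,11-bis-O-TBDPS) | CC(C)CC(=O)O[C@@H]1OC=C(CO[Si](c3ccccc3)(c3ccccc3)C(C)(C)C)[C@H]2C[C@H](OC(=O)/C=C/c3ccc(O[Si](C)(C)C(C)(C)C)cc3)[C@](O)(CO[Si](c3ccccc3)(c3ccccc3)C(C)(C)C)[C@@H]12 | intermediate
39 | luzonoid A | CC(C)CC(=O)O[C@@H]1OC=C(CO)[C@H]2C[C@H](OC(=O)/C=C/c3ccc(O)cc3)[C@](O)(CO)[C@@H]12 | target

Total step count: 28. Longest linear sequence: 25 steps (from 5 through steps 3–25, 27 and 28).

Steps most likely to fail

Step 14. What may go wrong: the tethered carboxyl opens the epoxide at the less hindered secondary C7 instead of the tertiary C8 (regiochemical leakage to the isomeric 11,7-lactone), or C8 ionises and loses stereochemical fidelity. Fallback: setting out from epoxy acid 19, the carboxyl is first methylated with Me3SiCHN2 to the epoxy methyl ester F1, and the epoxide is then hydrolysed with dilute aqueous HClO4 in THF at 0 °C (short exposure, which the silyl ethers tolerate). Water, a small untethered nucleophile, opens protonated trisubstituted epoxides at the tertiary carbon with inversion, so the 7β,8α-diol methyl ester forms directly and the route is rejoined at 21.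

Step 7. What may go wrong: incomplete control of the enolate geometry or of the enolate face (low diastereo- or enantioselectivity), or drift of the β,γ-alkene into conjugation during enolisation. Fallback: setting out from ester 9, LiN(i-Pr)2 and Me3SiCl in THF at −78 °C give the E(O) trimethylsilyl ketene acetal F2, which rearranges on warming to the racemic anti trimethylsilyl ester F3 (one enantiomer drawn). Aqueous work-up gives the racemic acid, that is 12 together with its enantiomer F4. Acid 12 is separated by crystallisation of its 1-phenylethylammonium salt F5 (one enantiomer of the amine, whichever gives the crystalline salt with 12) and set free with dilute acid, and the route is rejoined at 12.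

Step 23. What may go wrong: loss of the C7 silyl ether together with the anomeric one, or ring-opening and β-elimination of the liberated lactol before it is acylated. Fallback: setting out from 30, both TES groups are removed with HF·pyridine to give the 1,7-diol lactol F6. The isovalerate is then put on by a Mitsunobu esterification with isovaleric acid (PPh3, DIAD, THF, 0 °C), which activates only the hemiacetal hydroxyl (the neopentyl-type secondary C7 hydroxyl and the tertiary C8 hydroxyl are inert) and lets the carboxylate enter on the convex β face. This gives the 7β-alcohol directly and the route is rejoined at 34.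

Further compounds
F1 | step 14 | methyl ester of epoxy acid 19 (7β,8β-epoxide; O1 TBS; O10 TBDPS) | COC(=O)C[C@H]1C[C@@H]2O[C@]2(CO[Si](c3ccccc3)(c3ccccc3)C(C)(C)C)[C@H]1CO[Si](C)(C)C(C)(C)C
F2 | step 7 | E(O) trimethylsilyl ketene acetal of ester 9 | C=CC/C=C/CO/C(=C\C(=C)CO[Si](c1ccccc1)(c1ccccc1)C(C)(C)C)O[Si](C)(C)C
F3 | step 7 | trimethylsilyl ester of the racemic anti acid (2S,3R enantiomer drawn) | C=C[C@@H](CC=C)[C@@H](C(=C)CO[Si](c1ccccc1)(c1ccccc1)C(C)(C)C)C(=O)O[Si](C)(C)C
F4 | step 7 | (2R,3S)-enantiomer of acid 12 | C=C[C@H](CC=C)[C@H](C(=C)CO[Si](c1ccccc1)(c1ccccc1)C(C)(C)C)C(=O)O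
F5 | step 7 | 1-phenylethylammonium salt of acid 12 (the SMILES omits the configuration of the amine) | C=C[C@@H](CC=C)[C@@H](C(=C)CO[Si](c1ccccc1)(c1ccccc1)C(C)(C)C)C(=O)[O-].CC([NH3+])c1ccccc1
F6 | step 23 | 1,7-diol lactol (1β,7β,8α-triol; 10,11-bis-O-TBDPS) | O[C@@H]1OC=C(CO[Si](c3ccccc3)(c3ccccc3)C(C)(C)C)[C@H]2C[C@H](O)[C@](O)(CO[Si](c3ccccc3)(c3ccccc3)C(C)(C)C)[C@@H]12
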